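**Strategy.** Everything rests on disconnecting C4–C4a of the lower (epigallocatechin) pyran ring. C4 is the only carbon of that ring that is not a stereocentre, and C4a is the only position ortho to O1 on the lower A ring that is still free once C8 carries the upper flavan. The key step, an intramolecular Friedel–Crafts epoxy–arene cyclisation, lets C4a open a terminal oxirane at C4: one C–C bond closes the ring and releases the 3-OH, with the cis C2/C3 pair already fixed by Sharpless kinetic resolution and Mitsunobu inversion. Its precursor is the (R)-aryl[(R)-oxiranyl]methyl ether of a 3,5-dibenzyloxyphenol that already bears the complete upper flavan ortho to oxygen.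

Key step: step 8

Remark: flavan numbering (O1, C2, C3, C4, C4a, C5–C8, C8a) is used for both halves; "upper" is the 7,3′,4′-trioxygenated 4-arylflavan (2S,4R, 2,4-trans), "lower" the epigallocatechin unit (2R,3R, 2,3-cis).

Step 1
Reactants: 1 7-hydroxy-4H-chromen-4-one
Product: 2 7-(benzyloxy)-4H-chromen-4-one
Conditions: BnBr, K2CO3, DMF, rt
Reagents that add atoms: benzyl bromide, BrCc1ccccc1
Why: Williamson ether synthesis: the acidic 7-OH is benzylated under mild carbonate conditions that leave the chromone intact; no stereocentre is formed.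

Step 2
Reactants: 2 7-(benzyloxy)-4H-chromen-4-one; 3 [3,4-bis(benzyloxy)phenyl]boronic acid
Product: 4 (2S)-7-(benzyloxy)-2-[3,4-bis(benzyloxy)phenyl]chroman-4-one
Conditions: Pd(OCOCF3)2 (5 mol%), (R)-t-BuPyOx (6 mol%), NH4PF6 (30 mol%), H2O (5 equiv), ClCH2CH2Cl, 60 °C
Reagents that add atoms: none
Why: Pd(II)/pyridine-oxazoline-catalysed asymmetric conjugate addition of an arylboronic acid to a chromone: the ligand decides the enone face to which the aryl–Pd species adds and so sets C2 as S (the (R)-ligand is the antipode expected to give 2S), and the Pd enolate is protonated by water without base that could racemise the flavanone by retro-oxa-Michael opening.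

Step 3
Reactants: 4 (2S)-7-(benzyloxy)-2-[3,4-bis(benzyloxy)phenyl]chroman-4-one
Product: 5 (2S,4S)-7-(benzyloxy)-2-[3,4-bis(benzyloxy)phenyl]chroman-4-ol
Conditions: NaBH4, THF/MeOH, 0 °C
Reagents that add atoms: none
Why: Borohydride reduction of the aryl ketone: axial hydride attack on the ring with the 2-aryl group equatorial should give mainly the 2,4-cis (4S) alcohol, but the C4 configuration is irrelevant because C4 is ionised in step 4.

Step 4
Reactants: 5 (2S,4S)-7-(benzyloxy)-2-[3,4-bis(benzyloxy)phenyl]chroman-4-ol; 6 3,5-bis(benzyloxy)phenol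
Product: 7 3,5-bis(benzyloxy)-2-[(2S,4R)-7-(benzyloxy)-2-[3,4-bis(benzyloxy)phenyl]chroman-4-yl]phenol
Conditions: 6 (4 equiv), BF3·OEt2 (0.3 equiv), CH2Cl2, −40 → 0 °C
Reagents that add atoms: none
Why: Friedel–Crafts alkylation through the flavan-4-yl cation (stabilised by O1 and the para 7-benzyloxy group, as in proanthocyanidin couplings): the phenol should react at the carbon ortho to its free OH and para to a benzyloxy group, which is less hindered than the carbon between the two benzyl ethers, and pseudo-axial attack anti to the pseudo-equatorial 2-aryl group sets C4 as R (2,4-trans).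

Step 5
Reactants: 8 3,4,5-tris(benzyloxy)benzaldehyde; 9 vinylmagnesium bromide
Product: 10 rac-1-[3,4,5-tris(benzyloxy)phenyl]prop-2-en-1-ol
Conditions: THF, 0 °C; then H2O/NH4Cl
Reagents that add atoms: none
Why: Grignard 1,2-addition of the vinyl nucleophile to the aromatic aldehyde gives the racemic secondary allylic alcohol that supplies C2, C3 and C4 of the lower pyran ring.

Step 6
Reactants: 10 rac-1-[3,4,5-tris(benzyloxy)phenyl]prop-2-en-1-ol
Product: 11 (S)-[(2R)-oxiran-2-yl][3,4,5-tris(benzyloxy)phenyl]methanol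
Conditions: Ti(OiPr)4, L-(+)-DIPT, t-BuOOH (0.55 equiv), 4 Å MS, CH2Cl2, −20 °C
Reagents that add atoms: tert-butyl hydroperoxide, CC(C)(C)OO
Why: Sharpless kinetic resolution of a secondary allylic alcohol: with L-(+)-DIPT the (R)-enantiomer of 10 should be epoxidised fast and with the usual erythro (anti) selectivity, the titanium-bound carbinol directing oxygen to one alkene face to give the (S)-carbinol/(R)-oxirane isomer, while (S)-10 stays behind and is separated.

Step 7
Reactants: 7 3,5-bis(benzyloxy)-2-[(2S,4R)-7-(benzyloxy)-2-[3,4-bis(benzyloxy)phenyl]chroman-4-yl]phenol; 11 (S)-[(2R)-oxiran-2-yl][3,4,5-tris(benzyloxy)phenyl]methanol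
Product: 12 (2R)-2-[(R)-{3,5-bis(benzyloxy)-2-[(2S,4R)-7-(benzyloxy)-2-[3,4-bis(benzyloxy)phenyl]chroman-4-yl]phenoxy}[3,4,5-tris(benzyloxy)phenyl]methyl]oxirane
Conditions: PPh3, DIAD, toluene, 0 °C → rt
Reagents that add atoms: none
Why: Mitsunobu etherification: the only acidic OH of 7 displaces the oxyphosphonium of the secondary carbinol by SN2, inverting the future C2 from S to R, while the electron-withdrawing oxirane next to the carbinol carbon disfavours SN1 ionisation.

Step 8
Reactants: 12 (2R)-2-[(R)-{3,5-bis(benzyloxy)-2-[(2S,4R)-7-(benzyloxy)-2-[3,4-bis(benzyloxy)phenyl]chroman-4-yl]phenoxy}[3,4,5-tris(benzyloxy)phenyl]methyl]oxirane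
Product: 13 (2R,3R)-5,7-bis(benzyloxy)-8-[(2S,4R)-7-(benzyloxy)-2-[3,4-bis(benzyloxy)phenyl]chroman-4-yl]-2-[3,4,5-tris(benzyloxy)phenyl]chroman-3-ol
Conditions: AuCl3 (5 mol%), AgOTf (15 mol%), ClCH2CH2Cl, 0 °C → rt
Reagents that add atoms: none
Why: The Lewis acid activates the oxirane oxygen and the phloroglucinol-type carbon C4a (ortho to O1 and to the C5 benzyloxy group, para to the C7 benzyloxy group) attacks the terminal oxirane carbon C4 in an SN2-like Friedel–Crafts alkylation, followed by rearomatisation; this is the known gold(III)- or fluoroalcohol-promoted cyclialkylation of aryl glycidyl ethers to chroman-3-ols. The pyran ring is closed in the 6-endo mode (both oxirane carbons end up in the ring, C4–O is the bond broken) by forming the C4–C4a bond. No new stereocentre is created: C3 keeps the oxirane configuration because only the CH2 terminus reacts and C2 is a spectator, so the (2R,3R)-cis pair set in steps 6 and 7 is carried over unchanged. The step needs endo rather than 5-exo opening (attack at C3), which the unhindered primary terminus should secure against a secondary carbon flanked by the aryloxy-bearing C2, and it needs site selectivity on the arene, which the substrate enforces because C8 is blocked by the upper flavan and C6 cannot reach the oxirane. Competing ionisation of the benzylic C2–O1 ether is disfavoured by the electron-withdrawing oxirane next to C2 and by the mild, catalytic conditions.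

Step 9
Reactants: 13 (2R,3R)-5,7-bis(benzyloxy)-8-[(2S,4R)-7-(benzyloxy)-2-[3,4-bis(benzyloxy)phenyl]chroman-4-yl]-2-[3,4,5-tris(benzyloxy)phenyl]chroman-3-ol
Product: 14 (2R,3R)-8-[(2S,4R)-2-(3,4-dihydroxyphenyl)-7-hydroxychroman-4-yl]-2-(3,4,5-trihydroxyphenyl)chroman-3,5,7-triol
Conditions: H2 (1 atm), Pd(OH)2/C, THF/MeOH, rt
Reagents that add atoms: none
Why: Catalytic hydrogenolysis of the eight benzyl ethers under neutral conditions, the standard global deprotection of benzylated proanthocyanidins, should leave the pyran C2–O1 bonds, the interflavan C4–C8 bond and all four stereocentres untouched.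

**Compound list**

1 | 7-hydroxy-4H-chromen-4-one | O=c1ccoc2cc(O)ccc12 | starting material
2 | 7-(benzyloxy)-4H-chromen-4-one | O=c1ccoc2cc(OCc3ccccc3)ccc12 | intermediate
3 | [3,4-bis(benzyloxy)phenyl]boronic acid | OB(O)c1ccc(OCc2ccccc2)c(OCc2ccccc2)c1 | starting material
4 | (2S)-7-(benzyloxy)-2-[3,4-bis(benzyloxy)phenyl]chroman-4-one | c1ccccc1COc1ccc2c(c1)O[C@H](c1ccc(OCc3ccccc3)c(OCc3ccccc3)c1)CC2=O | intermediate
5 | (2S,4S)-7-(benzyloxy)-2-[3,4-bis(benzyloxy)phenyl]chroman-4-ol | c1ccccc1COc1ccc2c(c1)O[C@H](c1ccc(OCc3ccccc3)c(OCc3ccccc3)c1)C[C@@H]2O | intermediate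
6 | 3,5-bis(benzyloxy)phenol | Oc1cc(OCc2ccccc2)cc(OCc2ccccc2)c1 | starting material
7 | 3,5-bis(benzyloxy)-2-[(2S,4R)-7-(benzyloxy)-2-[3,4-bis(benzyloxy)phenyl]chroman-4-yl]phenol | c1ccccc1COc1ccc2c(c1)O[C@H](c1ccc(OCc3ccccc3)c(OCc3ccccc3)c1)C[C@H]2c1c(OCc3ccccc3)cc(OCc3ccccc3)cc1O | intermediate
8 | 3,4,5-tris(benzyloxy)benzaldehyde | O=Cc1cc(OCc2ccccc2)c(OCc2ccccc2)c(OCc2ccccc2)c1 | starting material
9 | vinylmagnesium bromide | C=C[Mg]Br | starting material
10 | rac-1-[3,4,5-tris(benzyloxy)phenyl]prop-2-en-1-ol | OC(C=C)c1cc(OCc2ccccc2)c(OCc2ccccc2)c(OCc2ccccc2)c1 | intermediate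
11 | (S)-[(2R)-oxiran-2-yl][3,4,5-tris(benzyloxy)phenyl]methanol | O[C@@H](c1cc(OCc2ccccc2)c(OCc2ccccc2)c(OCc2ccccc2)c1)[C@H]1CO1 | intermediate
12 | (2R)-2-[(R)-{3,5-bis(benzyloxy)-2-[(2S,4R)-7-(benzyloxy)-2-[3,4-bis(benzyloxy)phenyl]chroman-4-yl]phenoxy}[3,4,5-tris(benzyloxy)phenyl]methyl]oxirane | c1ccccc1COc1ccc2c(c1)O[C@H](c1ccc(OCc3ccccc3)c(OCc3ccccc3)c1)C[C@H]2c1c(OCc3ccccc3)cc(OCc3ccccc3)cc1O[C@H](c1cc(OCc3ccccc3)c(OCc3ccccc3)c(OCc3ccccc3)c1)[C@H]4CO4 | intermediate
13 | (2R,3R)-5,7-bis(benzyloxy)-8-[(2S,4R)-7-(benzyloxy)-2-[3,4-bis(benzyloxy)phenyl]chroman-4-yl]-2-[3,4,5-tris(benzyloxy)phenyl]chroman-3-ol | c1ccccc1COc1ccc2c(c1)O[C@H](c1ccc(OCc3ccccc3)c(OCc3ccccc3)c1)C[C@H]2c1c(OCc3ccccc3)cc(OCc3ccccc3)c2c1O[C@H](c1cc(OCc3ccccc3)c(OCc3ccccc3)c(OCc3ccccc3)c1)[C@H](O)C2 | intermediate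
14 | (2R,3R)-8-[(2S,4R)-2-(3,4-dihydroxyphenyl)-7-hydroxychroman-4-yl]-2-(3,4,5-trihydroxyphenyl)chroman-3,5,7-triol | Oc1ccc2c(c1)O[C@H](c1ccc(O)c(O)c1)C[C@H]2c1c(O)cc(O)c2c1O[C@H](c1cc(O)c(O)c(O)c1)[C@H](O)C2 | target

**Step count.** Total: 9 steps. Longest linear sequence: 7 steps (1, 2, 3, 4, 7, 8, 9); the side branch (5, 6) joins at step 7.

**Steps most likely to fail**

Step 8 (key step). The oxirane may be opened at the wrong carbon (5-exo attack at C3, giving a dihydrobenzofuran), or the Lewis acid may ionise the benzylic C2–O1 ether, with O→C migration and loss of the C2 configuration. The fallback reverses the polarity of the same C4–C4a bond formation and sets out from 7. Bromination with NBS and catalytic i-Pr2NH in CH2Cl2 at 0 °C, at the only free position ortho to the hydroxyl, would give 2-bromo-3,5-bis(benzyloxy)-6-[(2S,4R)-7-(benzyloxy)-2-[3,4-bis(benzyloxy)phenyl]chroman-4-yl]phenol F1. Mitsunobu coupling of F1 with 11 (PPh3, DIAD, toluene) would give the bromo analogue of 12, (2R)-2-[(R)-{2-bromo-3,5-bis(benzyloxy)-6-[(2S,4R)-7-(benzyloxy)-2-[3,4-bis(benzyloxy)phenyl]chroman-4-yl]phenoxy}[3,4,5-tris(benzyloxy)phenyl]methyl]oxirane F2. Bromine–lithium exchange (n-BuLi, THF, −78 °C, then warming) would let the aryllithium open the oxirane at its unhindered terminal carbon under non-acidic conditions, and aqueous work-up comes back to the route at 13.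

Step 7. The ortho-flavanyl group may make the etherification slow, and partial ionisation of the activated carbinol would erode the C2 configuration. The fallback moves the etherification to the unhindered phenol and sets out from 6 and 11. Their Mitsunobu coupling (PPh3, DIAD, toluene) would give (2R)-2-[(R)-[3,5-bis(benzyloxy)phenoxy][3,4,5-tris(benzyloxy)phenyl]methyl]oxirane F3. Under the conditions of step 8, F3 should cyclise to (2R,3R)-5,7-bis(benzyloxy)-2-[3,4,5-tris(benzyloxy)phenyl]chroman-3-ol F4, which is not isolated. Alcohol 5 and BF3·OEt2 are then added to the same flask at −40 °C, so that the flavan-4-yl cation is captured at C8 of F4, the usual site for 5,7-di-O-benzyl flavan-3-ols, and the route is rejoined at 13. The lower pyran ring is still the last ring of the skeleton to be formed, now just before the interflavan bond instead of after it.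

Step 4. Site selectivity may be poor (attack at the carbon between the two benzyl ethers, or double alkylation), and facial selectivity at C4 may be incomplete. The fallback delivers the flavanyl group from the phenol oxygen and sets out from 5 and 6. Mitsunobu O-alkylation (PPh3, DIAD, THF) would give (2S,4R)-7-(benzyloxy)-2-[3,4-bis(benzyloxy)phenyl]-4-[3,5-bis(benzyloxy)phenoxy]chromane F5. Catalytic Sc(OTf)3 in CH2Cl2 at −78 → −20 °C would then ionise the benzylic ether and return the cation within the ion pair to the neighbouring ortho carbon (Fries-type O→C migration, the logic of aryl O- to C-glycoside rearrangement), again anti to the 2-aryl group, coming back to the route at 7.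

**Further compounds**

F1 | step 8 | 2-bromo-3,5-bis(benzyloxy)-6-[(2S,4R)-7-(benzyloxy)-2-[3,4-bis(benzyloxy)phenyl]chroman-4-yl]phenol | c1ccccc1COc1ccc2c(c1)O[C@H](c1ccc(OCc3ccccc3)c(OCc3ccccc3)c1)C[C@H]2c1c(OCc3ccccc3)cc(OCc3ccccc3)c(Br)c1O
F2 | step 8 | (2R)-2-[(R)-{2-bromo-3,5-bis(benzyloxy)-6-[(2S,4R)-7-(benzyloxy)-2-[3,4-bis(benzyloxy)phenyl]chroman-4-yl]phenoxy}[3,4,5-tris(benzyloxy)phenyl]methyl]oxirane | c1ccccc1COc1ccc2c(c1)O[C@H](c1ccc(OCc3ccccc3)c(OCc3ccccc3)c1)C[C@H]2c1c(OCc3ccccc3)cc(OCc3ccccc3)c(Br)c1O[C@H](c1cc(OCc3ccccc3)c(OCc3ccccc3)c(OCc3ccccc3)c1)[C@H]4CO4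
F3 | step 7 | (2R)-2-[(R)-[3,5-bis(benzyloxy)phenoxy][3,4,5-tris(benzyloxy)phenyl]methyl]oxirane | O(Cc1ccccc1)c1cc(OCc2ccccc2)cc(c1)O[C@H](c1cc(OCc2ccccc2)c(OCc2ccccc2)c(OCc2ccccc2)c1)[C@H]1CO1
F4 | step 7 | (2R,3R)-5,7-bis(benzyloxy)-2-[3,4,5-tris(benzyloxy)phenyl]chroman-3-ol | O(Cc1ccccc1)c1cc(OCc3ccccc3)c2c(c1)O[C@H](c1cc(OCc3ccccc3)c(OCc3ccccc3)c(OCc3ccccc3)c1)[C@H](O)C2
F5 | step 4 | (2S,4R)-7-(benzyloxy)-2-[3,4-bis(benzyloxy)phenyl]-4-[3,5-bis(benzyloxy)phenoxy]chromane | c1ccccc1COc1ccc2c(c1)O[C@H](c1ccc(OCc3ccccc3)c(OCc3ccccc3)c1)C[C@H]2Oc1cc(OCc3ccccc3)cc(OCc3ccccc3)c1
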